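**Strategy.** Everything rests on cutting ring A of the flavone at C4a–C5: C5, C6, C7 and C8, each oxygen-bearing, are taken as one block from the four ring carbons of dimethyl squarate, and rings B/C come as a 2-aryl-3-methoxy-4-pyrone. In a single thermolysis the cyclobutenone opens to a dienylketene that closes onto pyrone C5 (the enol-ether β-carbon next to the point of attachment, C6), building the benzo ring with its four oxygens already distinguished. The precursor is the pyrone joined at C6 to a 4-methoxycyclobut-2-enone carrying OMe at C2 and OBn at C3; keeping the carbinol oxygen as a methyl ether delivers 8-OMe directly and avoids an air-sensitive hydroquinone.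

Key step: step 6

Remark (assumption): the target has no stereogenic element, so it is made as the one achiral compound; 9 and 11 are racemic at the cyclobutenone C4, a centre that step 6 removes.
Remark (design): the aryl group is attached by cross-coupling to a preformed pyrone, because an oxidative furan-to-pyrone ring expansion needs free halogen, which would also attack the electron-rich benzyloxyphenyl ring.

Step 1
Reactants: 1 3-hydroxy-4H-pyran-4-one (pyromeconic acid)
Product: 2 2-bromo-3-hydroxy-4H-pyran-4-one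
Conditions: NBS (1.05 equiv), MeCN, 0 °C → rt
Reagents that add atoms: N-bromosuccinimide, O=C1CCC(=O)N1Br
Why: Electrophilic bromination of the enol should go to C2, the enol α-carbon and the only ring position activated by the 3-OH, which is also the site where this ring system is hydroxymethylated.

Step 2
Reactants: 2 2-bromo-3-hydroxy-4H-pyran-4-one
Product: 3 2-bromo-3-methoxy-4H-pyran-4-one
Conditions: MeI, K2CO3, acetone, rt
Reagents that add atoms: iodomethane, CI
Why: Williamson O-methylation of the acidic enol (maltol-type, pKa near 8) with carbonate as base is the standard way to 3-methoxy-4-pyrones and is mild enough to leave the C2–Br bond alone.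

Step 3
Reactants: 3 2-bromo-3-methoxy-4H-pyran-4-one; 4 4-(benzyloxy)phenylboronic acid
Product: 5 2-[4-(benzyloxy)phenyl]-3-methoxy-4H-pyran-4-one
Conditions: Pd(dppf)Cl2 (3 mol%), K2CO3, dioxane/H2O, 80 °C
Reagents that add atoms: none
Why: Suzuki–Miyaura coupling: the C2–Br bond of 3 is a vinylogous acyl bromide that should undergo oxidative addition readily, and the benzyl ether and the pyrone ring tolerate carbonate at 80 °C.

Step 4
Reactants: 5 2-[4-(benzyloxy)phenyl]-3-methoxy-4H-pyran-4-one; 6 dimethyl squarate (3,4-dimethoxycyclobut-3-ene-1,2-dione)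
Product: 9 4-{6-[4-(benzyloxy)phenyl]-5-methoxy-4-oxo-4H-pyran-2-yl}-2,3,4-trimethoxycyclobut-2-en-1-one (racemic), via 6-lithiopyrone 7 (not isolated), via lithium cyclobutenolate 8 (not isolated)
Conditions: LiTMP (from TMPH, n-BuLi), THF, −78 °C; transfer into 6, THF, −78 °C; MeOTf (1.5 equiv), −78 → −20 °C; Et3N, aq. NaHCO3
Reagents that add atoms: methyl trifluoromethanesulfonate, COS(=O)(=O)C(F)(F)F
Why: Deprotonative lithiation by a hindered amide should take the C6–H next to the ring oxygen (the counterpart of chromone C2–H, with no conjugate addition of the base), the vinyllithium adds 1,2 to one carbonyl of the squarate, and the lithium alkoxide is O-methylated in the flask by methyl triflate; the new carbinol centre is racemic and is lost in step 6.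

Step 5
Reactants: 9 4-{6-[4-(benzyloxy)phenyl]-5-methoxy-4-oxo-4H-pyran-2-yl}-2,3,4-trimethoxycyclobut-2-en-1-one (racemic); 10 benzyl alcohol
Product: 11 3-(benzyloxy)-4-{6-[4-(benzyloxy)phenyl]-5-methoxy-4-oxo-4H-pyran-2-yl}-2,4-dimethoxycyclobut-2-en-1-one (racemic)
Conditions: BnOH (8 equiv), CSA (10 mol%), 4 Å MS, CH2Cl2, rt
Reagents that add atoms: none
Why: Acid-catalysed vinylogous transesterification (conjugate addition–elimination through the O-protonated enone) should exchange only the C3 methoxy, the one β-alkoxy group of the cyclobutenone, while the C2 methoxy, the tertiary methyl ether and the pyrone methyl ether are not activated; excess alcohol and uptake of methanol by the sieves drive the equilibrium.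

Step 6
Reactants: 11 3-(benzyloxy)-4-{6-[4-(benzyloxy)phenyl]-5-methoxy-4-oxo-4H-pyran-2-yl}-2,4-dimethoxycyclobut-2-en-1-one (racemic)
Product: 14 7-(benzyloxy)-2-[4-(benzyloxy)phenyl]-5-hydroxy-3,6,8-trimethoxy-4H-chromen-4-one, via dienylketene 12 (not isolated), via 4aH-chromene-4,5-dione 13 (not isolated)
Conditions: degassed PhMe (0.01 M), 110 °C, Ar
Reagents that add atoms: none
Why: Heating should cause conrotatory 4π electrocyclic opening of the C1–C4 bond in which the C4 methoxy donor turns outward and the pyronyl group inward, so that dienylketene 12 has the pyrone cis to the ketene. The ketene carbon then bonds to the nucleophilic pyrone C5 in a thermal disrotatory 6π electrocyclisation (ketene C=C, enol-ether C=C, pyrone C5=C6) that forms C5–C4a and closes ring A as dienone 13, whose 4a-H, flanked by two carbonyls, moves to oxygen and aromatises the ring. This is the Moore rearrangement of 4-aryl, 4-heteroaryl or 4-alkenyl 4-hydroxy(alkoxy)cyclobutenones, its nearest relative being the annulation of a chromone to a xanthone. No stereocentre is created, and the racemic C4 of 11 disappears. The step needs outward rotation of the ether oxygen, secured by the donor torquoselectivity of OMe, and closure at one site only, secured because the cyclobutenone sits on pyrone C6, whose only carbon neighbour is C5; this fixes the map ketene carbon to chelated 5-OH, C2 to 6-OMe, C3 to 7-OBn and C4 to 8-OMe. The methyl ether also shuts off lactonisation to a furanone and gives a chelated phenol in place of an oxidisable hydroquinone.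

Step 7
Reactants: 14 7-(benzyloxy)-2-[4-(benzyloxy)phenyl]-5-hydroxy-3,6,8-trimethoxy-4H-chromen-4-one
Product: 15 5,7-dihydroxy-2-(4-hydroxyphenyl)-3,6,8-trimethoxy-4H-chromen-4-one (target)
Conditions: H2 (1 atm), 10% Pd/C, EtOAc/MeOH, rt
Reagents that add atoms: none
Why: Catalytic hydrogenolysis should cleave both aryl benzyl ethers (O-debenzylation) while the methyl ethers, the chelated 5-OH and the tetrasubstituted C2=C3 bond of the flavone stay untouched under 1 atm of hydrogen.

**Compound list**

1 | 3-hydroxy-4H-pyran-4-one (pyromeconic acid) | O=c1ccocc1O | starting material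
2 | 2-bromo-3-hydroxy-4H-pyran-4-one | O=c1ccoc(Br)c1O | intermediate
3 | 2-bromo-3-methoxy-4H-pyran-4-one | COc1c(Br)occc1=O | intermediate
4 | 4-(benzyloxy)phenylboronic acid | OB(O)c1ccc(OCc2ccccc2)cc1 | starting material
5 | 2-[4-(benzyloxy)phenyl]-3-methoxy-4H-pyran-4-one | COc1c(-c2ccc(OCc3ccccc3)cc2)occc1=O | intermediate
6 | dimethyl squarate (3,4-dimethoxycyclobut-3-ene-1,2-dione) | COC1=C(OC)C(=O)C1=O | starting material
7 | {6-[4-(benzyloxy)phenyl]-5-methoxy-4-oxo-4H-pyran-2-yl}lithium (not isolated) | [Li]c1cc(=O)c(OC)c(-c2ccc(OCc3ccccc3)cc2)o1 | intermediate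
8 | lithium 1-{6-[4-(benzyloxy)phenyl]-5-methoxy-4-oxo-4H-pyran-2-yl}-2,3-dimethoxy-4-oxocyclobut-2-en-1-olate (racemic, not isolated) | [Li+].[O-]C1(c2cc(=O)c(OC)c(-c3ccc(OCc4ccccc4)cc3)o2)C(OC)=C(OC)C1=O | intermediate
9 | 4-{6-[4-(benzyloxy)phenyl]-5-methoxy-4-oxo-4H-pyran-2-yl}-2,3,4-trimethoxycyclobut-2-en-1-one (racemic) | COC1=C(OC)C(OC)(c2cc(=O)c(OC)c(-c3ccc(OCc4ccccc4)cc3)o2)C1=O | intermediate
10 | benzyl alcohol | OCc1ccccc1 | starting material
11 | 3-(benzyloxy)-4-{6-[4-(benzyloxy)phenyl]-5-methoxy-4-oxo-4H-pyran-2-yl}-2,4-dimethoxycyclobut-2-en-1-one (racemic) | COC1=C(OCc2ccccc2)C(OC)(c2cc(=O)c(OC)c(-c3ccc(OCc4ccccc4)cc3)o2)C1=O | intermediate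
12 | (3Z)-3-(benzyloxy)-4-{6-[4-(benzyloxy)phenyl]-5-methoxy-4-oxo-4H-pyran-2-yl}-2,4-dimethoxybuta-1,3-dien-1-one (dienylketene, pyronyl cis to the ketene-bearing carbon, not isolated) | O=C=C(OC)/C(OCc1ccccc1)=C(OC)\c1cc(=O)c(OC)c(-c2ccc(OCc3ccccc3)cc2)o1 | intermediate
13 | 7-(benzyloxy)-2-[4-(benzyloxy)phenyl]-3,6,8-trimethoxy-4aH-chromene-4,5-dione (racemic at C4a, not isolated) | COC1=C(OCc2ccccc2)C(OC)=C2OC(-c3ccc(OCc4ccccc4)cc3)=C(OC)C(=O)C2C1=O | intermediate
14 | 7-(benzyloxy)-2-[4-(benzyloxy)phenyl]-5-hydroxy-3,6,8-trimethoxy-4H-chromen-4-one | COc1c(OCc2ccccc2)c(OC)c2oc(-c3ccc(OCc4ccccc4)cc3)c(OC)c(=O)c2c1O | intermediate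
15 | 5,7-dihydroxy-2-(4-hydroxyphenyl)-3,6,8-trimethoxy-4H-chromen-4-one (5,7,4'-trihydroxy-3,6,8-trimethoxyflavone, achiral) | COc1c(O)c(OC)c2oc(-c3ccc(O)cc3)c(OC)c(=O)c2c1O | target

**Step count.** Total: 7 steps. Longest linear sequence: 7 steps (1 → 15).

**Steps most likely to fail**

Step 6 (key step). What may go wrong: ring opening may set in only at temperatures where the dienylketene also oligomerises or is intercepted by phenol already formed, and part of the ether may rotate inward and so be unable to close. The fallback sets out from 8 and returns at 14: the carbinol oxygen is left free, the classical substrate type for this rearrangement, and the methyl group is put on after the annulation. Quenching 8 with aq. NH4Cl instead of MeOTf should give 4-{6-[4-(benzyloxy)phenyl]-5-methoxy-4-oxo-4H-pyran-2-yl}-4-hydroxy-2,3-dimethoxycyclobut-2-en-1-one F1. The exchange of step 5 should then give 3-(benzyloxy)-4-{6-[4-(benzyloxy)phenyl]-5-methoxy-4-oxo-4H-pyran-2-yl}-4-hydroxy-2-methoxycyclobut-2-en-1-one F2. Thermolysis (degassed p-xylene, 138 °C) should pass through the hydroxy dienylketene F3 and the 8-hydroxy-4aH-chromene-4,5-dione F4 to 7-(benzyloxy)-2-[4-(benzyloxy)phenyl]-5,8-dihydroxy-3,6-dimethoxy-4H-chromen-4-one F5. This hydroquinone is kept under argon and methylated at the non-chelated 8-OH (MeI 1.05 equiv, K2CO3, acetone, rt), the 5-OH being held by the C4 carbonyl, to give 14.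

Step 5. What may go wrong: the acid may ionise the C4–OMe bond (loss of methanol towards cyclobutenedione-type products, or alkoxy scrambling at C4) faster than it exchanges the C3 methoxy, or the equilibrium may stall short of completion. The fallback sets out from 6 and 10 and returns at 11: the benzyl group is installed before the C–C bond is made, at the price of regiocontrol. Mono-exchange of 6 with 10 (1 equiv, cat. Et3N, CH2Cl2, chromatographic separation from unchanged and doubly exchanged ester) should give 3-(benzyloxy)-4-methoxycyclobut-3-ene-1,2-dione F6. Addition of 7 at −78 °C should give the two alkoxides lithium 2-(benzyloxy)-1-{6-[4-(benzyloxy)phenyl]-5-methoxy-4-oxo-4H-pyran-2-yl}-3-methoxy-4-oxocyclobut-2-en-1-olate F7 and its 3-(benzyloxy)-2-methoxy isomer F8 without useful selectivity. Trapping with MeOTf should give 11 and its regioisomer 2-(benzyloxy)-4-{6-[4-(benzyloxy)phenyl]-5-methoxy-4-oxo-4H-pyran-2-yl}-3,4-dimethoxycyclobut-2-en-1-one F9, which would be separated by chromatography and assigned by HMBC before the route continues from 11.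

Step 4. What may go wrong: the amide base may deprotonate at a competing site or add to the pyrone and open it, the lithiopyrone may self-condense before it meets the squarate, and methyl triflate may also alkylate the pyrone carbonyl. The fallback sets out from 5 and returns at 9: metalation, addition and methylation are separated. Zincation of 5 with TMPZnCl·LiCl (THF, rt), a base that metalates chromones next to the ring oxygen, should give chlorido{6-[4-(benzyloxy)phenyl]-5-methoxy-4-oxo-4H-pyran-2-yl}zinc F10, and iodolysis (I2, THF) 2-[4-(benzyloxy)phenyl]-6-iodo-3-methoxy-4H-pyran-4-one F11. Iodine–magnesium exchange (iPrMgCl·LiCl, THF, −40 °C) should give the pyronylmagnesium chloride F12, which adds to 6 to give the chloromagnesium cyclobutenolate F13. Work-up with aq. NH4Cl should give the carbinol named above as F1, and MeI/Ag2O (MeCN, rt) should methylate the tertiary alcohol to give 9.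

**Further compounds**

F1 | step 6 | 4-{6-[4-(benzyloxy)phenyl]-5-methoxy-4-oxo-4H-pyran-2-yl}-4-hydroxy-2,3-dimethoxycyclobut-2-en-1-one (racemic) | COC1=C(OC)C(O)(c2cc(=O)c(OC)c(-c3ccc(OCc4ccccc4)cc3)o2)C1=O
F2 | step 6 | 3-(benzyloxy)-4-{6-[4-(benzyloxy)phenyl]-5-methoxy-4-oxo-4H-pyran-2-yl}-4-hydroxy-2-methoxycyclobut-2-en-1-one (racemic) | COC1=C(OCc2ccccc2)C(O)(c2cc(=O)c(OC)c(-c3ccc(OCc4ccccc4)cc3)o2)C1=O
F3 | step 6 | (3Z)-3-(benzyloxy)-4-{6-[4-(benzyloxy)phenyl]-5-methoxy-4-oxo-4H-pyran-2-yl}-4-hydroxy-2-methoxybuta-1,3-dien-1-one (hydroxy dienylketene) | O=C=C(OC)/C(OCc1ccccc1)=C(O)\c1cc(=O)c(OC)c(-c2ccc(OCc3ccccc3)cc2)o1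
F4 | step 6 | 7-(benzyloxy)-2-[4-(benzyloxy)phenyl]-8-hydroxy-3,6-dimethoxy-4aH-chromene-4,5-dione (racemic at C4a) | COC1=C(OCc2ccccc2)C(O)=C2OC(-c3ccc(OCc4ccccc4)cc3)=C(OC)C(=O)C2C1=O
F5 | step 6 | 7-(benzyloxy)-2-[4-(benzyloxy)phenyl]-5,8-dihydroxy-3,6-dimethoxy-4H-chromen-4-one | COc1c(OCc2ccccc2)c(O)c2oc(-c3ccc(OCc4ccccc4)cc3)c(OC)c(=O)c2c1O
F6 | step 5 | 3-(benzyloxy)-4-methoxycyclobut-3-ene-1,2-dione | COC1=C(OCc2ccccc2)C(=O)C1=O
F7 | step 5 | lithium 2-(benzyloxy)-1-{6-[4-(benzyloxy)phenyl]-5-methoxy-4-oxo-4H-pyran-2-yl}-3-methoxy-4-oxocyclobut-2-en-1-olate (racemic) | [Li+].[O-]C1(c2cc(=O)c(OC)c(-c3ccc(OCc4ccccc4)cc3)o2)C(OCc2ccccc2)=C(OC)C1=O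
F8 | step 5 | lithium 3-(benzyloxy)-1-{6-[4-(benzyloxy)phenyl]-5-methoxy-4-oxo-4H-pyran-2-yl}-2-methoxy-4-oxocyclobut-2-en-1-olate (racemic) | [Li+].[O-]C1(c2cc(=O)c(OC)c(-c3ccc(OCc4ccccc4)cc3)o2)C(OC)=C(OCc2ccccc2)C1=O
F9 | step 5 | 2-(benzyloxy)-4-{6-[4-(benzyloxy)phenyl]-5-methoxy-4-oxo-4H-pyran-2-yl}-3,4-dimethoxycyclobut-2-en-1-one (racemic) | COC1=C(OCc2ccccc2)C(=O)C1(OC)c1cc(=O)c(OC)c(-c2ccc(OCc3ccccc3)cc2)o1
F10 | step 4 | chlorido{6-[4-(benzyloxy)phenyl]-5-methoxy-4-oxo-4H-pyran-2-yl}zinc | COc1c(-c2ccc(OCc3ccccc3)cc2)oc([Zn]Cl)cc1=O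
F11 | step 4 | 2-[4-(benzyloxy)phenyl]-6-iodo-3-methoxy-4H-pyran-4-one | COc1c(-c2ccc(OCc3ccccc3)cc2)oc(I)cc1=O
F12 | step 4 | chlorido{6-[4-(benzyloxy)phenyl]-5-methoxy-4-oxo-4H-pyran-2-yl}magnesium | COc1c(-c2ccc(OCc3ccccc3)cc2)oc([Mg]Cl)cc1=O
F13 | step 4 | chloromagnesium 1-{6-[4-(benzyloxy)phenyl]-5-methoxy-4-oxo-4H-pyran-2-yl}-2,3-dimethoxy-4-oxocyclobut-2-en-1-olate (racemic) | COC1=C(OC)C(O[Mg]Cl)(c2cc(=O)c(OC)c(-c3ccc(OCc4ccccc4)cc3)o2)C1=O
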